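**Strategy.** C5 of the pyrrolidine-2,4-dione ring sits between N1 and the C4 ketone, so it can be unmasked as the carbon of an N-sulfinyl imine. The 3,3,3-trichloro-2-methylpropyl group is the N1-acyl chain minus CO2H. The C5–CH2 bond is therefore made by a decarboxylative radical union of two acyl-type carbons: photoredox decarboxylation of (R)-4,4,4-trichloro-3-methylbutanoic acid and addition of the primary radical to an (R)-tert-butanesulfinyl glyoxal imine that already carries C4, the gem-dimethyl C3 and C2. One operation assembles the C2–C5 chain with its side chain and sets C5 from sulfur. N-acylation with the (S)-acid and imide-forming lactamisation finish the ring.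

Key step: step 10

Remark (assumption): the facial sense of the LiCCl3 addition is taken from the lithium-chelated syn-s-cis model of N-enoyl bornane-10,2-sultams (attack on the face remote from C3 of the bornane), i.e. (2R)-sultam gives the (3S) adduct and (2S)-sultam the (3R) adduct. Both sultam antipodes are used, so an opposite sense would only exchange them.

**Step 1**
Reactants: 1 (1R)-(+)-2,10-camphorsultam [(2S)-bornane-10,2-sultam]; 2 (E)-but-2-enoyl chloride
Product: 3 (2S)-N-[(E)-but-2-enoyl]bornane-10,2-sultam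
Conditions: NaH, toluene, 0 °C; then 2, 0 °C → rt
Reagents that add atoms: none
Why: N-acylation of the sultam sodium salt with an acid chloride (standard loading of the Oppolzer auxiliary); no stereocentre is touched.

**Step 2**
Reactants: 3 N-crotonyl (2S)-sultam
Product: 4 (2S)-N-[(3R)-4,4,4-trichloro-3-methylbutanoyl]bornane-10,2-sultam
Conditions: CHCl3 (3 equiv), LiHMDS (1.5 equiv), THF, −78 °C, 15 min; then 3, −78 °C; sat. aq NH4Cl at −78 °C
Reagents that add atoms: chloroform, ClC(Cl)Cl
Why: Michael addition of trichloromethyllithium to the N-enoyl sultam; lithium chelation of C=O and a sulfonyl oxygen should hold the enoyl unit syn-s-cis so that the β-carbon is attacked on the face remote from C3 of the bornane, setting (3R).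

**Step 3**
Reactants: 4 trichloromethyl adduct
Product: 5 (3R)-4,4,4-trichloro-3-methylbutanoic acid
Conditions: LiOH·H2O, 30 % H2O2, THF/H2O (3:1), 0 °C; Na2SO3; 1 M HCl to pH 2
Reagents that add atoms: hydrogen peroxide, OO
Why: hydroperoxide cleavage of the N-acyl sultam (auxiliary removal); the weakly basic LiOOH should avoid retro-Michael loss of the CCl3 group, and the β-stereocentre is not enolisable.

**Step 4**
Reactants: 6 (1S)-(−)-2,10-camphorsultam [(2R)-bornane-10,2-sultam]; 2 (E)-but-2-enoyl chloride
Product: 7 (2R)-N-[(E)-but-2-enoyl]bornane-10,2-sultam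
Conditions: NaH, toluene, 0 °C; then 2, 0 °C → rt
Reagents that add atoms: none
Why: same N-acylation as step 1, in the enantiomeric series.

**Step 5**
Reactants: 7 N-crotonyl (2R)-sultam
Product: 8 (2R)-N-[(3S)-4,4,4-trichloro-3-methylbutanoyl]bornane-10,2-sultam
Conditions: CHCl3 (3 equiv), LiHMDS (1.5 equiv), THF, −78 °C, 15 min; then 7, −78 °C; sat. aq NH4Cl at −78 °C
Reagents that add atoms: chloroform, ClC(Cl)Cl
Why: Michael addition of LiCCl3 as in step 2; the enantiomeric auxiliary should set (3S) by the same chelated model.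

**Step 6**
Reactants: 8 trichloromethyl adduct
Product: 9 (3S)-4,4,4-trichloro-3-methylbutanoic acid
Conditions: LiOH·H2O, 30 % H2O2, THF/H2O (3:1), 0 °C; Na2SO3; 1 M HCl to pH 2
Reagents that add atoms: hydrogen peroxide, OO
Why: hydroperoxide cleavage of the N-acyl sultam as in step 3, without touching the stereocentre.

**Step 7**
Reactants: 10 tert-butyl acetoacetate
Product: 11 tert-butyl 2,2-dimethyl-3-oxobutanoate
Conditions: MeI (2.5 equiv), K2CO3 (3 equiv), acetone, reflux
Reagents that add atoms: iodomethane, CI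
Why: double C-alkylation (SN2) of the β-keto ester enolate installs the gem-dimethyl carbon that becomes C3.

**Step 8**
Reactants: 11 tert-butyl 2,2-dimethyl-3-oxobutanoate
Product: 12 tert-butyl 2,2-dimethyl-3,4-dioxobutanoate (handled as its hydrate until dried)
Conditions: SeO2 (1.2 equiv), 1,4-dioxane/H2O (30:1), 95 °C; filter, toluene azeotrope
Reagents that add atoms: selenium dioxide, O=[Se]=O
Why: Riley oxidation of a methyl ketone to the glyoxal; the acetyl CH3 is the only enolisable position (pinacolone-type substrate).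

**Step 9**
Reactants: 12 keto aldehyde; 13 (R)-2-methylpropane-2-sulfinamide
Product: 14 tert-butyl (4E)-4-{[(R)-tert-butylsulfinyl]imino}-2,2-dimethyl-3-oxobutanoate
Conditions: 4 Å MS, PPTS (5 mol %), CH2Cl2, rt
Reagents that add atoms: none
Why: condensation of the sulfinamide with the aldehyde (Ellman imine formation); the ketone is shielded by the adjacent quaternary carbon, and the (E)-aldimine should form.

**Step 10**
Reactants: 14 keto N-sulfinyl imine; 5 (3R)-4,4,4-trichloro-3-methylbutanoic acid
Product: 15 tert-butyl (4R,6R)-4-{[(R)-tert-butylsulfinyl]amino}-7,7,7-trichloro-2,2,6-trimethyl-3-oxoheptanoate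
Conditions: 14 (1.0 equiv), 5 (1.3 equiv), 9-mesityl-3,6-di-tert-butyl-10-phenylacridinium BF4 (5 mol %), K2CO3 (0.2 equiv), PhCF3, 450 nm LEDs, rt, N2
Reagents that add atoms: none
Why: The photoexcited acridinium oxidises the carboxylate of 5, loss of CO2 gives the primary radical •CH2CH(CH3)CCl3, this adds to the imine carbon of 14, and the sulfinamidyl radical is reduced by the acridine radical and protonated in a redox-neutral cycle. The closest known reaction is the acridinium-photocatalysed decarboxylative alkylation of glyoxylate-derived N-sulfinyl imines, applied here to the keto analogue. No ring is closed. The new stereocentre (later C5) is controlled by the sulfinyl sulfur: in the s-cis (S=O/C=N) conformer the radical should enter anti to the tert-butyl group, which for the (R)-auxiliary is expected to give (4R), while the (6R) centre lies β to the radical carbon and is carried through unchanged. The step needs attack at carbon and not nitrogen of the O=C–C=N unit (polarity match of a nucleophilic alkyl radical with the electrophilic imine carbon, hindered N), no reaction at the neopentyl-type ketone, and survival of the CCl3 group. That survival is secured by the reductant-free oxidative cycle, since the acridine radical is too weak a reductant for an alkyl–CCl3 group and β-scission of the radical to propene and •CCl3 should be slow at rt.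

**Step 11**
Reactants: 15 sulfinamido keto ester; 9 (3S)-4,4,4-trichloro-3-methylbutanoic acid
Product: 18 tert-butyl (4R,6R)-7,7,7-trichloro-2,2,6-trimethyl-3-oxo-4-{[(3S)-4,4,4-trichloro-3-methylbutanoyl]amino}heptanoate, via amine hydrochloride 16 (not isolated), via acid chloride 17 (not isolated)
Conditions: (i) 15, HCl (4 M in dioxane, 2.2 equiv), MeOH, 0 °C, 30 min, concentrate; (ii) 9, (COCl)2, DMF (cat.), CH2Cl2, 0 °C → rt, concentrate; (iii) 16 + 17, CH2Cl2/sat. aq NaHCO3, 0 °C
Reagents that add atoms: none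
Why: acidolytic N-sulfinyl cleavage (the tert-butyl ester should survive brief cold HCl/MeOH) followed by Schotten–Baumann acylation; the α-amino ketone is kept as its salt until the fast acylation, so C4 should not epimerise and the tert-butyl ester blocks premature lactamisation.

**Step 12**
Reactants: 18 keto amide tert-butyl ester
Product: 21 (5R)-3,3-dimethyl-1-[(3S)-4,4,4-trichloro-3-methylbutanoyl]-5-[(2R)-3,3,3-trichloro-2-methylpropyl]pyrrolidine-2,4-dione, via keto acid 19 (not isolated), via keto acid chloride 20 (not isolated)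
Conditions: TFA/CH2Cl2 (1:3), 0 °C → rt, concentrate below 25 °C (toluene azeotrope); 1-chloro-N,N,2-trimethylprop-1-en-1-amine (1.2 equiv), CH2Cl2, 0 °C; then 2,6-lutidine (1.5 equiv), 0 °C → rt
Reagents that add atoms: none
Why: tert-butyl ester acidolysis, neutral acid chloride formation and intramolecular N-acylation of the secondary amide (5-exo-trig imide-forming lactamisation, the ring closure by which N-acylglutamic acids give N-acylpyroglutamates), helped by the gem-dimethyl effect; the weak hindered base should leave C5 untouched.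

**Compound list**
1 | (1R)-(+)-2,10-camphorsultam [(2S)-bornane-10,2-sultam] | O=S1(=O)C[C@@]23CC[C@@H](C[C@@H]2N1)C3(C)C | starting material
2 | (E)-but-2-enoyl chloride (crotonyl chloride) | C/C=C/C(=O)Cl | starting material
3 | (2S)-N-[(E)-but-2-enoyl]bornane-10,2-sultam | O=S1(=O)C[C@@]23CC[C@@H](C[C@@H]2N1C(=O)/C=C/C)C3(C)C | intermediate
4 | (2S)-N-[(3R)-4,4,4-trichloro-3-methylbutanoyl]bornane-10,2-sultam | O=S1(=O)C[C@@]23CC[C@@H](C[C@@H]2N1C(=O)C[C@@H](C)C(Cl)(Cl)Cl)C3(C)C | intermediate
5 | (3R)-4,4,4-trichloro-3-methylbutanoic acid | OC(=O)C[C@@H](C)C(Cl)(Cl)Cl | intermediate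
6 | (1S)-(−)-2,10-camphorsultam [(2R)-bornane-10,2-sultam] | O=S1(=O)C[C@]23CC[C@H](C[C@H]2N1)C3(C)C | starting material
7 | (2R)-N-[(E)-but-2-enoyl]bornane-10,2-sultam | O=S1(=O)C[C@]23CC[C@H](C[C@H]2N1C(=O)/C=C/C)C3(C)C | intermediate
8 | (2R)-N-[(3S)-4,4,4-trichloro-3-methylbutanoyl]bornane-10,2-sultam | O=S1(=O)C[C@]23CC[C@H](C[C@H]2N1C(=O)C[C@H](C)C(Cl)(Cl)Cl)C3(C)C | intermediate
9 | (3S)-4,4,4-trichloro-3-methylbutanoic acid | OC(=O)C[C@H](C)C(Cl)(Cl)Cl | intermediate
10 | tert-butyl acetoacetate | CC(=O)CC(=O)OC(C)(C)C | starting material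
11 | tert-butyl 2,2-dimethyl-3-oxobutanoate | CC(=O)C(C)(C)C(=O)OC(C)(C)C | intermediate
12 | tert-butyl 2,2-dimethyl-3,4-dioxobutanoate | CC(C)(C)OC(=O)C(C)(C)C(=O)C=O | intermediate
13 | (R)-2-methylpropane-2-sulfinamide | CC(C)(C)[S@](N)=O | starting material
14 | tert-butyl (4E)-4-{[(R)-tert-butylsulfinyl]imino}-2,2-dimethyl-3-oxobutanoate | CC(C)(C)[S@@](=O)/N=C/C(=O)C(C)(C)C(=O)OC(C)(C)C | intermediate
15 | tert-butyl (4R,6R)-4-{[(R)-tert-butylsulfinyl]amino}-7,7,7-trichloro-2,2,6-trimethyl-3-oxoheptanoate | CC(C)(C)[S@@](=O)N[C@H](C[C@@H](C)C(Cl)(Cl)Cl)C(=O)C(C)(C)C(=O)OC(C)(C)C | intermediate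
16 | tert-butyl (4R,6R)-4-amino-7,7,7-trichloro-2,2,6-trimethyl-3-oxoheptanoate hydrochloride | Cl.N[C@H](C[C@@H](C)C(Cl)(Cl)Cl)C(=O)C(C)(C)C(=O)OC(C)(C)C | intermediate
17 | (3S)-4,4,4-trichloro-3-methylbutanoyl chloride | O=C(Cl)C[C@H](C)C(Cl)(Cl)Cl | intermediate
18 | tert-butyl (4R,6R)-7,7,7-trichloro-2,2,6-trimethyl-3-oxo-4-{[(3S)-4,4,4-trichloro-3-methylbutanoyl]amino}heptanoate | O=C(C[C@H](C)C(Cl)(Cl)Cl)N[C@H](C[C@@H](C)C(Cl)(Cl)Cl)C(=O)C(C)(C)C(=O)OC(C)(C)C | intermediate
19 | (4R,6R)-7,7,7-trichloro-2,2,6-trimethyl-3-oxo-4-{[(3S)-4,4,4-trichloro-3-methylbutanoyl]amino}heptanoic acid | O=C(C[C@H](C)C(Cl)(Cl)Cl)N[C@H](C[C@@H](C)C(Cl)(Cl)Cl)C(=O)C(C)(C)C(=O)O | intermediate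
20 | (4R,6R)-7,7,7-trichloro-2,2,6-trimethyl-3-oxo-4-{[(3S)-4,4,4-trichloro-3-methylbutanoyl]amino}heptanoyl chloride | O=C(C[C@H](C)C(Cl)(Cl)Cl)N[C@H](C[C@@H](C)C(Cl)(Cl)Cl)C(=O)C(C)(C)C(=O)Cl | intermediate
21 | (5R)-3,3-dimethyl-1-[(3S)-4,4,4-trichloro-3-methylbutanoyl]-5-[(2R)-3,3,3-trichloro-2-methylpropyl]pyrrolidine-2,4-dione | C[C@H](C[C@@H]1C(=O)C(C)(C)C(=O)N1C(=O)C[C@H](C)C(Cl)(Cl)Cl)C(Cl)(Cl)Cl | target

**Total step count:** 12. **Longest linear sequence:** 6 steps (1 → 3 → 4 → 5 → 15 → 18 → 21, or equally 10 → 11 → 12 → 14 → 15 → 18 → 21).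

**Steps most likely to fail**

1. Step 10 (key step). The keto imine may direct the radical less cleanly than a glyoxylate imine: facial selectivity could erode, attack could occur at nitrogen, the yellow keto imine could be excited directly, or the product could epimerise next to the ketone under the carbonate. Fallback, setting out from 5 and 13 and returning at 15: ethyl glyoxylate is condensed with 13 (4 Å MS, CH2Cl2) to ethyl (E)-2-{[(R)-tert-butylsulfinyl]imino}acetate F1. The same acridinium-catalysed decarboxylative addition of 5 should then give ethyl (2R,4R)-2-{[(R)-tert-butylsulfinyl]amino}-5,5,5-trichloro-4-methylpentanoate F2. Saponification (LiOH, THF/H2O) gives (2R,4R)-2-{[(R)-tert-butylsulfinyl]amino}-5,5,5-trichloro-4-methylpentanoic acid F3. Activation with CDI and acylation of the lithium enolate of tert-butyl isobutyrate (LDA, THF, −78 °C, excess enolate) gives 15.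

2. Step 12. The amide nitrogen may close too slowly on the hindered acid chloride, so that cyclodehydration of the α-acylamino ketone towards an oxazole, decarboxylation of the β-keto acid or epimerisation at C5 compete. Fallback, setting out from 15 and returning at 21, inverts the order of the two N–C(O) bond formations. 4 M HCl in dioxane at rt removes both the sulfinyl group and the tert-butyl ester to give (4R,6R)-4-amino-7,7,7-trichloro-2,2,6-trimethyl-3-oxoheptanoic acid hydrochloride F4. Lactamisation with EDC·HCl/HOBt/N-methylmorpholine in CH2Cl2 gives (5R)-3,3-dimethyl-5-[(2R)-3,3,3-trichloro-2-methylpropyl]pyrrolidine-2,4-dione F5. N-deprotonation (LiHMDS, 1.0 equiv, THF, −78 °C) and acylation with acid chloride 17 (from 9) gives 21.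

3. Step 8. Hot selenous acid may over-oxidise the glyoxal to the keto acid or cleave the tert-butyl ester, and the hydrate may be hard to dry. Fallback, setting out from 11 and returning at 12: the kinetic lithium enolate (LiHMDS, THF, −78 °C) is brominated with NBS to tert-butyl 4-bromo-2,2-dimethyl-3-oxobutanoate F6, and Kornblum oxidation (DMSO, NaHCO3, rt → 50 °C) gives 12.

**Further compounds**
F1 | step 10 | ethyl (E)-2-{[(R)-tert-butylsulfinyl]imino}acetate | CC(C)(C)[S@@](=O)/N=C/C(=O)OCC
F2 | step 10 | ethyl (2R,4R)-2-{[(R)-tert-butylsulfinyl]amino}-5,5,5-trichloro-4-methylpentanoate | CC(C)(C)[S@@](=O)N[C@H](C[C@@H](C)C(Cl)(Cl)Cl)C(=O)OCC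
F3 | step 10 | (2R,4R)-2-{[(R)-tert-butylsulfinyl]amino}-5,5,5-trichloro-4-methylpentanoic acid | CC(C)(C)[S@@](=O)N[C@H](C[C@@H](C)C(Cl)(Cl)Cl)C(=O)O
F4 | step 12 | (4R,6R)-4-amino-7,7,7-trichloro-2,2,6-trimethyl-3-oxoheptanoic acid hydrochloride | Cl.N[C@H](C[C@@H](C)C(Cl)(Cl)Cl)C(=O)C(C)(C)C(=O)O
F5 | step 12 | (5R)-3,3-dimethyl-5-[(2R)-3,3,3-trichloro-2-methylpropyl]pyrrolidine-2,4-dione | C[C@H](C[C@@H]1C(=O)C(C)(C)C(=O)N1)C(Cl)(Cl)Cl
F6 | step 8 | tert-butyl 4-bromo-2,2-dimethyl-3-oxobutanoate | CC(C)(C)OC(=O)C(C)(C)C(=O)CBr
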